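## The problem

The target is a normal-series labdane: a trans-fused 4,4,10-trimethyldecalin whose ring B carries a tetrasubstituted C8=C9 alkene, an axial 6β-hydroxyl and a pseudoaxial 7α-acetoxy group, with a five-carbon chain on C9 that ends in a Z-trisubstituted allylic acetate (labdane numbering; 5S,6S,7S,10S,13Z).

Four contiguous stereocentres, C10–C5–C6–C7, have to be set. C10 is quaternary and cannot be corrected later, so it must be installed first and in the absolute sense. Once it is in place it can fix C5 through the preference for the trans ring fusion.

In the trans-decalin the syn-axial methyl groups on C4 and C10 shield the β-face of C6 and C7. Reagents arriving from the α-face can therefore deliver both the 6β-hydroxyl (hydride to a 6-ketone) and the 7α-oxygen. The same two methyl groups make the 6β-hydroxyl much less reactive than the C7 and C15 hydroxyls, which is the basis for putting acetate on C7 and C15 only.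

The fragile elements are the allylic C7 acetate next to a free hydroxyl (ionisation, elimination, acyl shift), the Z allylic acetate of the chain, and any α-ketol precursor (enediol isomerisation). Neither acetate survives organolithiums, hydrides or alkoxides, so both go on last. The chain is joined through an unactivated sp3–sp3 bond (C9–C11) beside the quaternary C10.

The feature that opens the key step is the 1,3-relationship of C6 and C8 across C7 in ring B. If C6 is an aldehyde carbon on C5 and C8 the carbonyl of a 2-oxopropyl arm (C9–C8–C7) on C10, then C7 is the only enolisable carbon that can close a six-membered ring. Aldol condensation across C6–C7 builds ring B with oxygen on C8 and unsaturation at C6=C7, which are the handles needed for C9 alkylation and for moving the oxygen from C8 to C6.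

## Retrosynthesis

**Acetates.** Target 26 is cut at the two ester C–O bonds to triol 25, and 25 at the O–Si bond to diol silyl ether 24. Acetylation is placed last because no earlier reagent (methyllithium, amide bases, borohydride) tolerates esters. The two secondary hydroxyls are distinguished by rate, since the 6β-hydroxyl of 25 is pressed between the C4 and C10 methyl groups. The forward step must acetylate C7 and C15 and stop.

**C6 and C7 oxygens.** Diol 24 comes from α-ketol 23 by reduction at C6, and 23 from enone 21 by hydroxylation at C7 through dienolate 22. A 6-ketone is preferred to an epoxide-opening approach because the trans-diaxial 6β,7α pattern would need a β-epoxide, formed on the hindered face. With the ketone, both new centres arise from α-face attack and the C8=C9 alkene is produced in the same operation that makes C7 nucleophilic. The forward steps need γ-deprotonation at C9, α-attack of the oxidant at C7, and α-face hydride at C6.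

**C8–C17 bond and oxygen shift.** Enone 21 is cut at the C8 methyl bond and its oxygen is moved back to C8, giving tertiary allylic alcohol 20 and then enone 19. C17 cannot be carried through the aldol because C8 is the carbonyl carbon there. Adding it as methyllithium is also what allows the oxygen to travel to C6, so one two-step transposition supplies both the methyl group and the C6 oxygen.

**C9–C11 bond.** Enone 19 is cut between C9 and C11 to enone 10 and homoallylic iodide 16, through enolate 17 and the kinetic C9 epimer 18. C9 is the α'-carbon of 10, so this is the one position where the ring is naturally nucleophilic. Cutting C11–C12 or C12–C13 instead would leave a functionalised stub on the decalin and cost extra steps. Iodide 16 comes from alcohol 15, which arises via borane 14 from diene 13, made from enyne silyl ether 12 and commercial (Z)-enynol 11. The Z-alkene is bought, not made.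

**C6–C7 bond (key step).** Enone 10 is opened across C6=C7 through aldol 9 to keto-aldehyde 8. This removes ring B and leaves a monocyclic compound with one stereocentre that matters (C10). Cutting C5–C6 or C9–C10 instead would require forming a bond to a fully substituted carbon during ring closure. The forward reaction needs only ring-size selectivity and the thermodynamic trans fusion.

**C8 oxygen and C5–C6 bond.** Keto-aldehyde 8 comes from allyl aldehyde 7 by Wacker oxidation. Aldehyde 7 comes from spiro-epoxide 6 by hydride-shift rearrangement, and 6 from ketone 5 by methylene transfer. The aldehyde carbon C6 is therefore the one carbon added to the ring carbonyl of 5. The order is fixed because a methyl ketone present earlier would compete for the ylide.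

**C9–C10 bond and the C10 stereocentre.** Ketone 5 is cut at the quaternary carbon to allyl enol carbonate 4, made via lithium enolate 3 from 2,2,6-trimethylcyclohexanone 1 and allyl chloroformate 2. Ketone 1 has a single enolisable position, so regiochemistry is not an issue and the chiral palladium catalyst sets C10.

## Roads not taken

**Alternative 1:** an acyclic trienal A1 would be cyclised by an iminium-catalysed intramolecular Diels–Alder reaction to the C6-formyl labdadiene A2, forming C5–C10 and C6–C7 and both rings at once.
- Merits: it is the most convergent plan. The side chain is in place, two rings and three stereocentres arise in one catalytic step, and if it worked it would be clearly shorter than the chosen route.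
- Weak points:
  - The diene terminus C10 is fully substituted and one of its substituents must sit inside the s-cis diene. The dienophile β-carbon carries the quaternary C4. The cycloaddition must therefore create a quaternary centre between two congested carbons, well beyond the simple trienals for which this activation is established.
  - A1 needs a tetrasubstituted alkene of defined geometry.
  - In A2 the formyl group from the E-enal is 6α and at the wrong oxidation level. It must be degraded to a ketone and reduced.
  - C7 must still be oxidised in the presence of several other allylic positions.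
- Comparison: the chosen plan gives up convergence but forms each bond by a reaction with close precedent, and it obtains the C6 and C8 oxygens from the ring-forming step itself.

**Alternative 2:** the but-2-ynoate ester A3 of a vinylcyclohexenol would undergo a thermal intramolecular Diels–Alder reaction to the tricyclic lactone A4, forming C7–C8 and C9–C10.
- Merits: no catalyst is needed. C10 is relayed from a carbinol centre that can be obtained in very high optical purity, which is better than a catalytic allylation that leaves some minor enantiomer. The C8 methyl and the C8=C9 alkene arrive in their final positions, whereas the chosen route spends three steps (alkylation, methyl addition, transposition) to reach that point.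
- Weak points:
  - C11 arrives as a lactone carbonyl and C1 carries an oxygen the target lacks. Reduction, C1 deoxygenation and a coupling at the allylic C11 (with SN2/SN2' ambiguity) are needed to attach C12–C16.
  - The C5=C6 alkene must be turned into 5α-H/6β-OH. Syn hydroboration from the open face would give the 6α-alcohol and need an oxidation–reduction correction.
  - C7 is still unoxidised.
  - The diene is twisted by the C4 gem-dimethyl group and the ester tether is conformationally reluctant.
- Comparison: against the better optical purity and direct alkene placement, the chosen plan sets an enrichment by crystallisation at enone 10 and a much shorter sequence after the key step.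

**Alternative 3:** (1R,5R)-verbenone A5 would take an allyl group by conjugate addition to give adduct A6, and TiCl4 would cleave the cyclobutane bond α to the ketone so that the tertiary C4 cation closes ring A onto the allyl terminus, giving octalenone A7.
- Merits: the chiral pool supplies C10 and C5 enantiopure, and the decalin is reached in two steps from A5. Both points are better than the chosen plan, which needs six steps to enone 10 and a catalytic step of high but incomplete selectivity.
- Weak points:
  - The cation must be trapped by a monosubstituted alkene to give a secondary cation. This competes with simple proton loss to an isopropenyl group or chloride capture, the usual fate of such ring openings.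
  - A7 has no handle at C6. It needs C6=C7 desaturation with regioselective enolisation toward C7, plus removal of the ring A alkene, before it converges on enone 10.
- Comparison: the step saving is small and the key step is less secure. The chosen plan has an aldol that can close only one ring, and its precursor already holds C6 at the aldehyde level.

Key step: step 6

Remark (assumption): labdane numbering is used for all bicyclic compounds (C4 gem-dimethyl carbon, C5/C10 ring fusion, C17 the C8 methyl, C11–C16 the chain). Aldehydes 7 and 8 are written as the C5 epimer that maps directly onto the target; the other epimer, if formed, is carried along because step 6 converges both.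

Step 1
Reactants: 1 2,2,6-trimethylcyclohexanone; 2 allyl chloroformate
Product: 4 allyl 2,6,6-trimethylcyclohex-1-en-1-yl carbonate, via lithium 2,6,6-trimethylcyclohex-1-en-1-olate 3 (not isolated)
Conditions: LiN(SiMe3)2, THF, 0 °C; then 2, −78 → 25 °C
Reagents that add atoms: none
Why: Ketone 1 has only one enolisable position, so a single fully substituted lithium enolate forms; hindered enolates of this kind are acylated on oxygen by chloroformates (enolate O-acylation), giving the allyl enol carbonate.

Step 2
Reactants: 4 allyl 2,6,6-trimethylcyclohex-1-en-1-yl carbonate
Product: 5 (2R)-2-allyl-2,6,6-trimethylcyclohexan-1-one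
Conditions: Pd2(dba)3 (2.5 mol%), (R)-t-Bu-PHOX (6 mol%), THF, 25 °C
Reagents that add atoms: none
Why: Decarboxylative asymmetric allylic alkylation (Tsuji allylation with a PHOX ligand): zerovalent palladium ionises the allyl carbonate, CO2 is lost and the enolate/π-allyl pair recombines in the chiral pocket; in this substrate class the (S)-ligand gives the (S)-ketone, so the (R)-ligand is chosen to give the (R)-ketone whose quaternary carbon becomes C10 of the target.

Step 3
Reactants: 5 (2R)-2-allyl-2,6,6-trimethylcyclohexan-1-one
Product: 6 (4R)-4-allyl-4,8,8-trimethyl-1-oxaspiro[2.5]octane (both configurations at the spiro carbon)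
Conditions: Me3S+ I−, n-BuLi, THF, −10 °C; then 5, −10 → 25 °C
Reagents that add atoms: trimethylsulfonium iodide, C[S+](C)C.[I-]
Why: Corey–Chaykovsky epoxidation; the small unstabilised sulfonium ylide adds irreversibly to a ketone that cannot enolise, and the betaine closes to the spiro-epoxide; the spiro configuration is irrelevant because that carbon is planarised in step 4.

Step 4
Reactants: 6 (4R)-4-allyl-4,8,8-trimethyl-1-oxaspiro[2.5]octane
Product: 7 (1S,6R)-6-allyl-2,2,6-trimethylcyclohexane-1-carbaldehyde
Conditions: BF3·OEt2 (cat.), CH2Cl2, −78 → 0 °C
Reagents that add atoms: none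
Why: Meinwald rearrangement; ionisation at the tertiary spiro carbon is followed by a 1,2-hydride shift from the CH2O carbon, the only shift that ends in a carbonyl group, so the aldehyde is expected; the carbinyl carbon (future C5) may form as an epimer mixture, which step 6 converges.

Step 5
Reactants: 7 (1S,6R)-6-allyl-2,2,6-trimethylcyclohexane-1-carbaldehyde
Product: 8 (1S,6R)-2,2,6-trimethyl-6-(2-oxopropyl)cyclohexane-1-carbaldehyde
Conditions: PdCl2 (10 mol%), Cu(OAc)2 (20 mol%), O2 (1 atm), DMA/H2O 7:1, 25 °C
Reagents that add atoms: water, O
Why: Tsuji–Wacker oxidation; divalent palladium activates the terminal alkene, water adds at the internal carbon (Markovnikov) and the copper/O2 couple reoxidises palladium; this oxidation is established for allyl groups on α-quaternary cyclohexanones, and the hindered aldehyde should be tolerated.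

Step 6
Reactants: 8 (1S,6R)-2,2,6-trimethyl-6-(2-oxopropyl)cyclohexane-1-carbaldehyde
Product: 10 (4aS,8aR)-5,5,8a-trimethyl-4a,5,6,7,8,8a-hexahydronaphthalen-2(1H)-one, via aldol adduct 9 (not isolated)
Conditions: KOH, MeOH, 25 → 60 °C
Reagents that add atoms: none
Why: Hydroxide enolises the ketone arm reversibly, and of the enolisable carbons only the methyl carbon C7 can reach the aldehyde through a six-membered transition state, because the C9 enolate and the aldehyde enolate at C5 could only close four-membered rings and the neopentyl aldehyde is too hindered for intermolecular aldol reaction. Addition of the C7 enolate to the aldehyde carbon C6 is a 6-(enolendo)-exo-trig closure of ring B and gives aldol 9; E1cB loss of water then gives the conjugated 6-en-8-one and pulls the equilibria forward. The closest known reaction type is the base-mediated intramolecular aldol condensation of 1,5-dicarbonyl compounds, as in the second stage of a Robinson annulation and in closures of Wacker-derived methyl ketones on α-quaternary rings. The only new stereocentre, C5, is under thermodynamic control: it is epimerisable in 8 (α to the aldehyde), in 9 through retro-aldol and re-addition, and in 10 as the γ-carbon through the dienolate. The trans-fused decalin with the C10 methyl and H5 both axial is expected to be the preferred isomer. C10, set in step 2, is untouched and so fixes the absolute configuration of C5. The step needs ring-size selectivity, secured by the 1,5-dicarbonyl relationship, and a preference for the conjugated over the deconjugated enone.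

Step 7
Reactants: 11 (2Z)-3-methylpent-2-en-4-yn-1-ol
Product: 12 tert-butyldimethyl{[(2Z)-3-methylpent-2-en-4-yn-1-yl]oxy}silane
Conditions: TBSCl, imidazole, DMF, 0 → 25 °C
Reagents that add atoms: tert-butyldimethylsilyl chloride, CC(C)(C)[Si](C)(C)Cl
Why: Standard silylation of a primary allylic alcohol; the silyl ether is chosen to survive the organolithium, enolate, chromium and hydride steps and to be removed by fluoride at the end.

Step 8
Reactants: 12 tert-butyldimethyl{[(2Z)-3-methylpent-2-en-4-yn-1-yl]oxy}silane
Product: 13 tert-butyldimethyl{[(2Z)-3-methylpenta-2,4-dien-1-yl]oxy}silane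
Conditions: H2 (1 atm, one equivalent), Pd/CaCO3 poisoned with Pb(OAc)2 (Lindlar catalyst), quinoline, hexane, 0 °C
Reagents that add atoms: none
Why: Lindlar semihydrogenation of a terminal conjugated enyne to the 1,3-diene; stopping after one equivalent of hydrogen with quinoline present should leave the trisubstituted Z-alkene untouched.

Step 9
Reactants: 13 tert-butyldimethyl{[(2Z)-3-methylpenta-2,4-dien-1-yl]oxy}silane
Product: 15 (3Z)-5-(tert-butyldimethylsilyloxy)-3-methylpent-3-en-1-ol, via B-alkyl-9-borabicyclononane 14 (not isolated)
Conditions: 9-borabicyclo[3.3.1]nonane, THF, 0 → 25 °C; then NaOH, H2O2, 0 °C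
Reagents that add atoms: hydrogen peroxide, OO
Why: Anti-Markovnikov hydroboration–oxidation; the hindered borane reacts with the monosubstituted terminal alkene of the diene much faster than with the trisubstituted one and places boron on the terminal carbon, and alkaline peroxide replaces boron by hydroxyl with the Z-alkene unchanged.

Step 10
Reactants: 15 (3Z)-5-(tert-butyldimethylsilyloxy)-3-methylpent-3-en-1-ol
Product: 16 tert-butyl{[(2Z)-5-iodo-3-methylpent-2-en-1-yl]oxy}dimethylsilane
Conditions: I2, PPh3, imidazole, CH2Cl2, 0 °C
Reagents that add atoms: iodine, II
Why: Appel-type iodination (Garegg–Samuelsson conditions); iodide displaces the oxyphosphonium group at the primary carbon under neutral conditions that keep the allylic silyl ether and the Z-alkene intact.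

Step 11
Reactants: 10 (4aS,8aR)-5,5,8a-trimethyl-4a,5,6,7,8,8a-hexahydronaphthalen-2(1H)-one; 16 tert-butyl{[(2Z)-5-iodo-3-methylpent-2-en-1-yl]oxy}dimethylsilane
Product: 19 15-(tert-butyldimethylsilyloxy)-17-norlabda-6,13Z-dien-8-one (9β chain; 9α-H; 5α-H; 10β-methyl), via lithium cross-conjugated enolate 17 (not isolated), via 9α-alkyl epimer 18 (not isolated)
Conditions: LiN(i-Pr)2, THF, −78 °C; then 16, HMPA, −78 → 0 °C; then NaOMe, MeOH, 25 °C
Reagents that add atoms: none
Why: Kinetic α'-deprotonation of the enone gives enolate 17, which is alkylated at C9 by the primary iodide in the presence of HMPA (enolate alkylation, as in α'-alkylation of isophorone-type enones); attack anti to the axial C10 methyl should give the axial 9α-epimer 18 first, and methoxide then equilibrates C9 to the equatorial 9β-chain epimer 19, whose axial 9α-H is needed in step 14.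

Step 12
Reactants: 19 15-(tert-butyldimethylsilyloxy)-17-norlabda-6,13Z-dien-8-one
Product: 20 15-(tert-butyldimethylsilyloxy)labda-6,13Z-dien-8β-ol (8α-methyl; 9α-H)
Conditions: MeLi, Et2O, −78 °C; then H2O
Reagents that add atoms: methyllithium, [Li]C
Why: 1,2-Addition of methyllithium to the enone carbonyl; attack from the α-face, away from the axial C10 methyl, should give mainly the 8β-alcohol, and either C8 epimer serves because C8 becomes sp2 in step 13.

Step 13
Reactants: 20 15-(tert-butyldimethylsilyloxy)labda-6,13Z-dien-8β-ol
Product: 21 15-(tert-butyldimethylsilyloxy)labda-7,13Z-dien-6-one (9α-H; 5α-H)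
Conditions: pyridinium chlorochromate, 4 Å molecular sieves, CH2Cl2, 25 °C
Reagents that add atoms: pyridinium chlorochromate (supplies the C6 oxygen), [O-][Cr](=O)(=O)Cl.c1cc[nH+]cc1
Why: Babler–Dauben oxidative transposition; the tertiary allylic chromate ester undergoes a [3,3] shift to the secondary C6 chromate, which is oxidised to the 8-methyl-7-en-6-one, so the oxygen function moves from C8 to C6 and the new methyl group ends on the alkene.

Step 14
Reactants: 21 15-(tert-butyldimethylsilyloxy)labda-7,13Z-dien-6-one
Product: 23 15-(tert-butyldimethylsilyloxy)-7α-hydroxylabda-8,13Z-dien-6-one, via potassium dienolate 22 (not isolated)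
Conditions: KN(SiMe3)2 (0.95 equiv), THF, −78 → 0 °C; then 2-(phenylsulfonyl)-3-phenyloxaziridine, −78 °C; then H2O
Reagents that add atoms: 2-(phenylsulfonyl)-3-phenyloxaziridine, O=S(=O)(c1ccccc1)N1OC1c1ccccc1
Why: With a slight deficit of base and warming, the enolates equilibrate to the through-conjugated dienolate 22 formed by loss of the axial 9α-H, which places the tetrasubstituted alkene at C8=C9; metal dienolates react with sulfonyloxaziridines at the α-carbon (Davis hydroxylation), and approach from the α-face, opposite the axial methyl groups on C4 and C10, should give the 7α-alcohol.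

Step 15
Reactants: 23 15-(tert-butyldimethylsilyloxy)-7α-hydroxylabda-8,13Z-dien-6-one
Product: 24 15-(tert-butyldimethylsilyloxy)labda-8,13Z-diene-6β,7α-diol
Conditions: NaBH4, CeCl3·7H2O, MeOH, −40 → 0 °C
Reagents that add atoms: none
Why: Luche-type borohydride reduction; the β-face of C6 is blocked by the syn-axial methyl groups on C4 and C10, so hydride should enter from the α-face and give the axial 6β-alcohol, while the cerium salt keeps the medium weakly basic and the reduction fast, which suppresses enediol isomerisation of the α-ketol.

Step 16
Reactants: 24 15-(tert-butyldimethylsilyloxy)labda-8,13Z-diene-6β,7α-diol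
Product: 25 labda-8,13Z-diene-6β,7α,15-triol
Conditions: n-Bu4NF, THF, 0 → 25 °C
Reagents that add atoms: none
Why: Fluoride cleavage of the primary silyl ether; non-acidic conditions avoid ionisation of the allylic C7 alcohol.

Step 17
Reactants: 25 labda-8,13Z-diene-6β,7α,15-triol
Product: 26 7α,15-diacetoxylabda-8,13Z-dien-6β-ol (the target)
Conditions: Ac2O (excess), pyridine, 4-(dimethylamino)pyridine (cat.), CH2Cl2, 0 → 25 °C
Reagents that add atoms: acetic anhydride, CC(=O)OC(C)=O
Why: Rate-controlled acetylation; the primary allylic C15 alcohol and the secondary allylic C7 alcohol are acylated, whereas an axial 6β-hydroxyl held between the C4 and C10 methyl groups is known in this ring system to resist acetic anhydride/pyridine, and the trans-diaxial arrangement of O6 and O7 disfavours acyl migration.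

## Compound list

1 | 2,2,6-trimethylcyclohexanone (racemic) | CC1CCCC(C)(C)C1=O | starting material
2 | allyl chloroformate | C=CCOC(Cl)=O | starting material
3 | lithium 2,6,6-trimethylcyclohex-1-en-1-olate | [Li]OC1=C(C)CCCC1(C)C | intermediate (not isolated)
4 | allyl 2,6,6-trimethylcyclohex-1-en-1-yl carbonate | C=CCOC(=O)OC1=C(C)CCCC1(C)C | intermediate
5 | (2R)-2-allyl-2,6,6-trimethylcyclohexan-1-one | O=C1C(C)(C)CCC[C@]1(C)CC=C | intermediate
6 | (4R)-4-allyl-4,8,8-trimethyl-1-oxaspiro[2.5]octane, both configurations at the spiro carbon | O1CC12C(C)(C)CCC[C@]2(C)CC=C | intermediate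
7 | (1S,6R)-6-allyl-2,2,6-trimethylcyclohexane-1-carbaldehyde | O=C[C@H]1C(C)(C)CCC[C@]1(C)CC=C | intermediate
8 | (1S,6R)-2,2,6-trimethyl-6-(2-oxopropyl)cyclohexane-1-carbaldehyde | O=C[C@H]1C(C)(C)CCC[C@]1(C)CC(C)=O | intermediate (key-step precursor)
9 | (4aS,8aR)-4-hydroxy-5,5,8a-trimethyloctahydronaphthalen-2(1H)-one, carbinol epimers | C1C(=O)CC(O)[C@H]2C(C)(C)CCC[C@]12C | intermediate (not isolated)
10 | (4aS,8aR)-5,5,8a-trimethyl-4a,5,6,7,8,8a-hexahydronaphthalen-2(1H)-one (trans-fused 6-en-8-one in labdane numbering) | C1C(=O)C=C[C@H]2C(C)(C)CCC[C@]12C | intermediate (key-step product)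
11 | (2Z)-3-methylpent-2-en-4-yn-1-ol | OC/C=C(/C)C#C | starting material
12 | tert-butyldimethyl{[(2Z)-3-methylpent-2-en-4-yn-1-yl]oxy}silane | CC(C)(C)[Si](C)(C)OC/C=C(/C)C#C | intermediate
13 | tert-butyldimethyl{[(2Z)-3-methylpenta-2,4-dien-1-yl]oxy}silane | CC(C)(C)[Si](C)(C)OC/C=C(/C)C=C | intermediate
14 | 9-[(3Z)-5-(tert-butyldimethylsilyloxy)-3-methylpent-3-en-1-yl]-9-borabicyclo[3.3.1]nonane | CC(C)(C)[Si](C)(C)OC/C=C(/C)CCB1C2CCCC1CCC2 | intermediate (not isolated)
15 | (3Z)-5-(tert-butyldimethylsilyloxy)-3-methylpent-3-en-1-ol | CC(C)(C)[Si](C)(C)OC/C=C(/C)CCO | intermediate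
16 | tert-butyl{[(2Z)-5-iodo-3-methylpent-2-en-1-yl]oxy}dimethylsilane | CC(C)(C)[Si](C)(C)OC/C=C(/C)CCI | intermediate
17 | lithium cross-conjugated enolate of 10 (O-lithio 6,8-dien-8-ol, ring fusion as in 10) | C1=C(O[Li])C=C[C@H]2C(C)(C)CCC[C@]12C | intermediate (not isolated)
18 | 15-(tert-butyldimethylsilyloxy)-17-norlabda-6,13Z-dien-8-one, 9α chain (9β-H) | CC(C)(C)[Si](C)(C)OC/C=C(/C)CC[C@@H]1C(=O)C=C[C@H]2C(C)(C)CCC[C@]12C | intermediate (not isolated)
19 | 15-(tert-butyldimethylsilyloxy)-17-norlabda-6,13Z-dien-8-one, 9β chain (9α-H) | CC(C)(C)[Si](C)(C)OC/C=C(/C)CC[C@H]1C(=O)C=C[C@H]2C(C)(C)CCC[C@]12C | intermediate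
20 | 15-(tert-butyldimethylsilyloxy)labda-6,13Z-dien-8β-ol (8α-methyl, 9α-H) | CC(C)(C)[Si](C)(C)OC/C=C(/C)CC[C@H]1[C@@](C)(O)C=C[C@H]2C(C)(C)CCC[C@]12C | intermediate
21 | 15-(tert-butyldimethylsilyloxy)labda-7,13Z-dien-6-one (9α-H, 5α-H) | CC(C)(C)[Si](C)(C)OC/C=C(/C)CC[C@H]1C(C)=CC(=O)[C@H]2C(C)(C)CCC[C@]12C | intermediate
22 | potassium 15-(tert-butyldimethylsilyloxy)labda-6,8,13Z-trien-6-olate | CC(C)(C)[Si](C)(C)OC/C=C(/C)CCC1=C(C)C=C(O[K])[C@H]2C(C)(C)CCC[C@]12C | intermediate (not isolated)
23 | 15-(tert-butyldimethylsilyloxy)-7α-hydroxylabda-8,13Z-dien-6-one | CC(C)(C)[Si](C)(C)OC/C=C(/C)CCC1=C(C)[C@H](O)C(=O)[C@H]2C(C)(C)CCC[C@]12C | intermediate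
24 | 15-(tert-butyldimethylsilyloxy)labda-8,13Z-diene-6β,7α-diol | CC(C)(C)[Si](C)(C)OC/C=C(/C)CCC1=C(C)[C@H](O)[C@@H](O)[C@H]2C(C)(C)CCC[C@]12C | intermediate
25 | labda-8,13Z-diene-6β,7α,15-triol | OC/C=C(/C)CCC1=C(C)[C@H](O)[C@@H](O)[C@H]2C(C)(C)CCC[C@]12C | intermediate
26 | 7α,15-diacetoxylabda-8,13Z-dien-6β-ol (5S,6S,7S,10S) | CC(=O)OC/C=C(/C)CCC1=C(C)[C@H](OC(C)=O)[C@@H](O)[C@H]2C(C)(C)CCC[C@]12C | target

## Step count and least certain steps

Total: 17 steps. Longest linear sequence: 13 steps (steps 1–6 and 11–17, from ketone 1). The side-chain branch is 4 steps (7–10) and joins at step 11.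

**Step 6 (key step).** Dehydration of the hindered aldolate may stall at 9. Prolonged hot hydroxide may also move the double bond out of conjugation toward C5=C6, which relieves the C4/C10 methyl interaction, or leave C5 incompletely equilibrated. Fallback: from 8, the ring is closed as an addition only, by kinetic deprotonation of the methyl ketone with LiN(SiMe3)2 in THF at −78 °C, and aldol 9 is isolated. It is converted with MsCl/Et3N into its mesylate, 4-(methanesulfonyloxy)-5,5,8a-trimethyloctahydronaphthalen-2(1H)-one F1, which DBU in toluene eliminates (E1cB) to return to 10. A brief treatment with catalytic NaOMe would then equilibrate C5 if needed.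

**Step 2.** Facial discrimination of the tetrasubstituted enolate by the PHOX complex is high but not complete, so a minor amount of the enantiomeric series would be carried through. Fallback: enrichment is done by crystallisation at the first unhindered carbonyl compound. Setting out from 10, semicarbazide hydrochloride/NaOAc gives the semicarbazone of 10 F2, which is recrystallised to optical purity and hydrolysed with aqueous HCl/THF, returning to 10.

**Step 3.** Addition of the ylide to a carbonyl flanked by two quaternary carbons may be slower than decomposition of the ylide. Fallback: from 5, titanium-mediated methylenation (Zn, CH2Br2, TiCl4) gives (1R)-1-allyl-1,3,3-trimethyl-2-methylidenecyclohexane F3. One equivalent of mCPBA (NaHCO3, CH2Cl2, 0 °C) then epoxidises the more electron-rich 1,1-disubstituted alkene in preference to the monosubstituted allyl group, returning to 6.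

**Step 11.** The hindered enolate may act as a base on the homoallylic iodide (E2 to diene 13) faster than it is alkylated at the neopentyl-type C9, with proton transfer returning 10. Fallback: the nucleophile is changed to a metalated hydrazone. From 10, 1,1-dimethylhydrazine (cat. AcOH, EtOH, reflux) gives the N,N-dimethylhydrazone of 10 F4. Deprotonation with LiN(i-Pr)2 and alkylation with 16 give the C9-alkylated hydrazone F5. Hydrolysis with aqueous Cu(OAc)2 in THF, followed by the NaOMe equilibration, returns to 19.

**Step 13.** The tertiary allylic alcohol may dehydrate to 6,8-dienes in the acidic chromium medium, the transposed oxygen must enter the congested C6 position, and the silyl ether may be partly lost. Fallback: transposition and oxidation are separated. From 20, catalytic Ph3SiOReO3 in Et2O (−50 → 0 °C) isomerises the alcohol to the secondary allylic alcohol 15-(tert-butyldimethylsilyloxy)labda-7,13Z-dien-6-ol F6 (6β expected from a suprafacial shift; either epimer serves). MnO2 in CH2Cl2 oxidises it, returning to 21.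

**Step 14.** Proton removal may occur at C5 or at the C8 methyl instead of C9, leading to hydroxylation at C5 or to an exocyclic alkene. The oxidant may show poor facial selectivity at C7. Base may also isomerise α-ketol 23 toward the conjugated 7-keto isomer or epimerise C5. Fallback: the site of deprotonation is fixed in a separate, reversible step. From 21, KOt-Bu in t-BuOH/THF followed by a quench into aqueous AcOH (kinetic α-protonation of the dienolate) gives the deconjugated ketone 15-(tert-butyldimethylsilyloxy)labda-8,13Z-dien-6-one F7. Its C7 methylene is now the most acidic and least hindered α-position. LiN(i-Pr)2 at −78 °C followed by the same oxaziridine returns to 23.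

## Further compounds

F1 | step 6 | 4-(methanesulfonyloxy)-5,5,8a-trimethyloctahydronaphthalen-2(1H)-one (mesylate of 9, carbinol epimers) | C1C(=O)CC(OS(C)(=O)=O)[C@H]2C(C)(C)CCC[C@]12C
F2 | step 2 | semicarbazone of 10 | C1C(=NNC(N)=O)C=C[C@H]2C(C)(C)CCC[C@]12C
F3 | step 3 | (1R)-1-allyl-1,3,3-trimethyl-2-methylidenecyclohexane | C=C1C(C)(C)CCC[C@]1(C)CC=C
F4 | step 11 | N,N-dimethylhydrazone of 10 | C1C(=NN(C)C)C=C[C@H]2C(C)(C)CCC[C@]12C
F5 | step 11 | N,N-dimethylhydrazone of 15-(tert-butyldimethylsilyloxy)-17-norlabda-6,13Z-dien-8-one (9α chain) | CC(C)(C)[Si](C)(C)OC/C=C(/C)CC[C@@H]1C(=NN(C)C)C=C[C@H]2C(C)(C)CCC[C@]12C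
F6 | step 13 | 15-(tert-butyldimethylsilyloxy)labda-7,13Z-dien-6β-ol (9α-H) | CC(C)(C)[Si](C)(C)OC/C=C(/C)CC[C@H]1C(C)=C[C@@H](O)[C@H]2C(C)(C)CCC[C@]12C
F7 | step 14 | 15-(tert-butyldimethylsilyloxy)labda-8,13Z-dien-6-one | CC(C)(C)[Si](C)(C)OC/C=C(/C)CCC1=C(C)CC(=O)[C@H]2C(C)(C)CCC[C@]12C
A1 | alternative 1 | acyclic trienal: (2E)-enal tethered through C4 gem-dimethyl and three methylenes to a tetrasubstituted diene bearing the silylated Z side chain | CC(C)(C)[Si](C)(C)OC/C=C(/C)CC/C(C(C)=C)=C(/C)CCCC(C)(C)/C=C/C=O
A2 | alternative 1 | trans-fused 15-(tert-butyldimethylsilyloxy)labda-8,13Z-diene with a 6α-formyl group | CC(C)(C)[Si](C)(C)OC/C=C(/C)CCC1=C(C)C[C@H](C=O)[C@H]2C(C)(C)CCC[C@]12C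
A3 | alternative 2 | (1S)-2,4,4-trimethyl-3-vinylcyclohex-2-en-1-yl but-2-ynoate | CC#CC(=O)O[C@H]1CCC(C)(C)C(C=C)=C1C
A4 | alternative 2 | tricyclic 5,8-diene γ-lactone (C11 carbonyl to the C1 oxygen, labdane numbering) | C1(C(=O)O3)=C(C)CC=C2C(C)(C)CC[C@H]3[C@]12C
A5 | alternative 3 | (1R,5R)-verbenone | CC1=CC(=O)[C@@H]2C[C@H]1C2(C)C
A6 | alternative 3 | 4-allyl-4,6,6-trimethylbicyclo[3.1.1]heptan-2-one, allyl anti to the gem-dimethyl bridge | C=CC[C@]1(C)CC(=O)[C@@H]2C[C@H]1C2(C)C
A7 | alternative 3 | 4,4,10-trimethyl-trans-octal-2-en-8-one (labdane numbering) | C1C(=O)CC[C@H]2C(C)(C)C=CC[C@]12C
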